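The two C–H bonds of the butanedioate chain are the disconnection: the adjacent stereocentres C2 (benzyl-bearing, next to the C1 methyl ester) and C3 (bearing the 4-hydroxyphenyl ring and the C4 acid) are created together by enantioselective syn-hydrogenation of a (Z)-2-aryl-3-benzylbutenedioic half-ester. The key step exploits the free C4 carboxylate on alkene carbon C3, flanked by the 4-hydroxyphenyl ring and cis to the C1 ester, as the anchor for a chiral ruthenium bisphosphine catalyst; the prenyl alkene on the other ring offers no such anchor. The precursor comes from a one-pot union of an arylcopper, dimethyl acetylenedicarboxylate and a benzylic bromide, followed by hydrolysis of the C4 ester alone.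

Key step: step 8

Assumption: the chain is numbered C1 (ester carbon), C2 (benzyl-bearing), C3 (aryl-bearing), C4 (acid carbon); step 8 is written for the bisphosphine enantiomer that delivers the 2S,3S acid.

Step 1
Reactants: 1 methyl 3-hydroxy-4-iodobenzoate; 2 prenylboronic acid pinacol ester
Product: 3 methyl 3-hydroxy-4-(3-methylbut-2-en-1-yl)benzoate
Conditions: Pd(OAc)2 (2 mol%), tBuXPhos (4 mol%), K3PO4 (aq), THF, 40 °C
Reagents that add atoms: none
Why: Suzuki–Miyaura coupling of the allylboronate, in which a bulky biarylphosphine on palladium should steer reductive elimination to the unsubstituted CH2 terminus of the allyl ligand and give the linear prenyl arene; the aryl iodide reacts at 40 °C without harm to the ester, and the phenol is left free here because an aryl silyl ether would be at risk in warm aqueous phosphate.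

Step 2
Reactants: 3 methyl 3-hydroxy-4-(3-methylbut-2-en-1-yl)benzoate
Product: 4 methyl 3-(tert-butyldimethylsilyloxy)-4-(3-methylbut-2-en-1-yl)benzoate
Conditions: TBSCl, imidazole, DMF, rt
Reagents that add atoms: tert-butyldimethylsilyl chloride, CC(C)(C)[Si](C)(C)Cl
Why: Imidazole-promoted O-silylation of the phenol; the aryl silyl ether masks the acidic OH through the hydride, bromination and organocopper steps and later falls to hydroxide in the same operation as the ester hydrolysis.

Step 3
Reactants: 4 methyl 3-(tert-butyldimethylsilyloxy)-4-(3-methylbut-2-en-1-yl)benzoate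
Product: 5 [3-(tert-butyldimethylsilyloxy)-4-(3-methylbut-2-en-1-yl)phenyl]methanol
Conditions: DIBAL-H (2.5 equiv), CH2Cl2, −78 to 0 °C; Rochelle salt
Reagents that add atoms: none
Why: DIBAL-H reduction of the aryl ester to the benzylic alcohol, with the isolated trisubstituted alkene and the silyl ether inert to the aluminium hydride.

Step 4
Reactants: 5 [3-(tert-butyldimethylsilyloxy)-4-(3-methylbut-2-en-1-yl)phenyl]methanol
Product: 6 3-(tert-butyldimethylsilyloxy)-4-(3-methylbut-2-en-1-yl)benzyl bromide
Conditions: CBr4, PPh3, CH2Cl2, 0 °C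
Reagents that add atoms: carbon tetrabromide, BrC(Br)(Br)Br
Why: Appel reaction through the alkoxyphosphonium bromide, which is neutral and generates no HBr that could add to the prenyl alkene or cleave the silyl ether.

Step 5
Reactants: 7 (4-bromophenoxy)(tert-butyl)dimethylsilane
Product: 8 4-(tert-butyldimethylsilyloxy)phenylmagnesium bromide (titrated THF solution)
Conditions: Mg turnings, I2 (cat.), THF, 40 °C
Reagents that add atoms: magnesium, [Mg]
Why: Grignard formation by magnesium insertion into the aryl bromide, which the aryl silyl ether tolerates.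

Step 6
Reactants: 8 4-(tert-butyldimethylsilyloxy)phenylmagnesium bromide; 9 dimethyl acetylenedicarboxylate; 6 3-(tert-butyldimethylsilyloxy)-4-(3-methylbut-2-en-1-yl)benzyl bromide
Product: 12 dimethyl (Z)-2-[4-(tert-butyldimethylsilyloxy)phenyl]-3-[3-(tert-butyldimethylsilyloxy)-4-(3-methylbut-2-en-1-yl)benzyl]but-2-enedioate, via arylcopper 10 (not isolated), via alkenylcopper 11 (not isolated)
Conditions: 8 (1.3 equiv), CuBr·SMe2 (1.3 equiv), THF, −40 °C; 9 (1.3 equiv), −78 °C, 1 h; 6 (1.0 equiv), HMPA (or DMPU), −78 to −20 °C; NH4Cl/NH3 (aq)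
Reagents that add atoms: none
Why: Three-component carbometalation–alkylation: transmetalation to monovalent copper gives the arylcopper, which adds syn across the electron-poor alkyne at −78 °C so that aryl and copper are cis, and the alkenylcopper is then C-benzylated by 6 with retention in the dipolar cosolvent before its copper allenolate form can scramble the geometry, which fixes the two ester groups cis (Z).

Step 7
Reactants: 12 dimethyl (Z)-2-[4-(tert-butyldimethylsilyloxy)phenyl]-3-[3-(tert-butyldimethylsilyloxy)-4-(3-methylbut-2-en-1-yl)benzyl]but-2-enedioate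
Product: 14 (Z)-2-(4-hydroxyphenyl)-3-[3-hydroxy-4-(3-methylbut-2-en-1-yl)benzyl]-4-methoxy-4-oxobut-2-enoic acid, via bis-phenol diester 13 (not isolated)
Conditions: LiOH·H2O (4 equiv), THF/MeOH/H2O, 0 °C to rt; hexane wash of the basic aqueous phase; AcOH to pH 5–6 at 0 °C, EtOAc; Et3N (1.1 equiv), product kept as its triethylammonium carboxylate
Reagents that add atoms: lithium hydroxide, [Li+].[OH-]
Why: Regioselective ester saponification with concurrent cleavage of both aryl silyl ethers: hydroxide first frees the phenoxides, the 4-phenoxide on C3 then donates through the C3=C2 bond into the C1 ester (a vinylogous carbonate anion) so that only the cross-conjugated C4 ester should be attacked, the new carboxylate shuts down a second hydrolysis, and holding the product at pH 5 or above as an ammonium carboxylate prevents closure to the maleic anhydride and acid-induced chroman formation from the o-prenylphenol.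

Step 8
Reactants: 14 (Z)-2-(4-hydroxyphenyl)-3-[3-hydroxy-4-(3-methylbut-2-en-1-yl)benzyl]-4-methoxy-4-oxobut-2-enoic acid (triethylammonium carboxylate)
Product: 15 (2S,3S)-2-(4-hydroxyphenyl)-3-[3-hydroxy-4-(3-methylbut-2-en-1-yl)benzyl]-4-methoxy-4-oxobutanoic acid (CNP0437978.1)
Conditions: Ru(OAc)2(H8-BINAP) (2 mol%, the enantiomer that gives the drawn configuration), H2 (100 bar), Et3N (1 equiv, from the salt), MeOH, 40 °C; cold pH 4–5 citrate buffer, EtOAc
Reagents that add atoms: none
Why: Proposed new method: the carboxylate of 14 should replace an acetate on divalent ruthenium and hold the C2=C3 bond at the metal, helped by the cis C1 ester carbonyl; heterolytic H2 activation then gives a ruthenium hydride that inserts the alkene, placing H on C3 and forming a five-membered ruthenacycle through C2, whose Ru–C bond is cleaved with retention by H2 or methanol, so both hydrogens arrive on one face. The closest known reaction type is the carboxylate-directed hydrogenation of tetrasubstituted 2-arylacrylic acids and of itaconate or maleate half-esters with ruthenium or rhodium atropisomeric bisphosphine catalysts; a 2-aryl-3-benzylmaleic half-ester combining both features has no direct model. No ring is closed. C3 is set by the face of hydride delivery, which the chiral bisphosphine dictates, and C2 follows from strict syn-addition to the Z alkene fixed in steps 6 and 7, which can give only the 2S,3S or 2R,3R pair. The step needs face selectivity, syn-specificity and chemoselectivity over the prenyl alkene: the first comes from the ligand, the second from the chelated alkyl intermediate, and the third from the fact that the isolated trisubstituted alkene has no coordinating group within reach of the metal. Mildly basic methanol spares the o-prenylphenol and the C3–H, which is alpha to a carboxylate, and no further step follows that could epimerise either centre.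

Compound list
1 | methyl 3-hydroxy-4-iodobenzoate | COC(=O)c1ccc(I)c(O)c1 | starting material
2 | prenylboronic acid pinacol ester | CC(C)=CCB1OC(C)(C)C(C)(C)O1 | starting material
3 | methyl 3-hydroxy-4-(3-methylbut-2-en-1-yl)benzoate | COC(=O)c1ccc(CC=C(C)C)c(O)c1 | intermediate
4 | methyl 3-(tert-butyldimethylsilyloxy)-4-(3-methylbut-2-en-1-yl)benzoate | COC(=O)c1ccc(CC=C(C)C)c(O[Si](C)(C)C(C)(C)C)c1 | intermediate
5 | [3-(tert-butyldimethylsilyloxy)-4-(3-methylbut-2-en-1-yl)phenyl]methanol | OCc1ccc(CC=C(C)C)c(O[Si](C)(C)C(C)(C)C)c1 | intermediate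
6 | 3-(tert-butyldimethylsilyloxy)-4-(3-methylbut-2-en-1-yl)benzyl bromide | BrCc1ccc(CC=C(C)C)c(O[Si](C)(C)C(C)(C)C)c1 | intermediate
7 | (4-bromophenoxy)(tert-butyl)dimethylsilane | CC(C)(C)[Si](C)(C)Oc1ccc(Br)cc1 | starting material
8 | 4-(tert-butyldimethylsilyloxy)phenylmagnesium bromide | CC(C)(C)[Si](C)(C)Oc1ccc([Mg]Br)cc1 | intermediate
9 | dimethyl acetylenedicarboxylate | COC(=O)C#CC(=O)OC | starting material
10 | 4-(tert-butyldimethylsilyloxy)phenylcopper (not isolated) | CC(C)(C)[Si](C)(C)Oc1ccc([Cu])cc1 | intermediate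
11 | alkenylcopper syn-adduct, dimethyl 2-[4-(tert-butyldimethylsilyloxy)phenyl]-3-cupriobut-2-enedioate with aryl and copper cis and the esters cis (not isolated) | COC(=O)/C([Cu])=C(\C(=O)OC)c1ccc(O[Si](C)(C)C(C)(C)C)cc1 | intermediate
12 | dimethyl (Z)-2-[4-(tert-butyldimethylsilyloxy)phenyl]-3-[3-(tert-butyldimethylsilyloxy)-4-(3-methylbut-2-en-1-yl)benzyl]but-2-enedioate | COC(=O)/C(Cc1ccc(CC=C(C)C)c(O[Si](C)(C)C(C)(C)C)c1)=C(\C(=O)OC)c1ccc(O[Si](C)(C)C(C)(C)C)cc1 | intermediate
13 | dimethyl (Z)-2-(4-hydroxyphenyl)-3-[3-hydroxy-4-(3-methylbut-2-en-1-yl)benzyl]but-2-enedioate (bis-phenol diester, present as its phenoxides, not isolated) | COC(=O)/C(Cc1ccc(CC=C(C)C)c(O)c1)=C(\C(=O)OC)c1ccc(O)cc1 | intermediate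
14 | (Z)-2-(4-hydroxyphenyl)-3-[3-hydroxy-4-(3-methylbut-2-en-1-yl)benzyl]-4-methoxy-4-oxobut-2-enoic acid (handled as its triethylammonium carboxylate; formula of the parent acid) | COC(=O)/C(Cc1ccc(CC=C(C)C)c(O)c1)=C(\C(=O)O)c1ccc(O)cc1 | intermediate
15 | (2S,3S)-2-(4-hydroxyphenyl)-3-[3-hydroxy-4-(3-methylbut-2-en-1-yl)benzyl]-4-methoxy-4-oxobutanoic acid | COC(=O)[C@@H](Cc1ccc(CC=C(C)C)c(O)c1)[C@H](C(=O)O)c1ccc(O)cc1 | target

Total step count: 8. Longest linear sequence: 7 steps (steps 1, 2, 3, 4, 6, 7, 8).

Steps most likely to fail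

1. Step 8. What may go wrong: the crowded tetrasubstituted alkene may not turn over, the catalyst may discriminate the two faces poorly, or the C2–ruthenium alkyl may leak to an O-bound enolate and erode syn-specificity. The fallback uses known auxiliary chemistry in place of hydrogenation; it sets out from Grignard reagent 8 and bromide 6 and returns at 15.
 - Fumaryl chloride is treated in turn with 2-(trimethylsilyl)ethanol (1 equiv, pyridine, −78 °C) and lithiated (R)-4-phenyloxazolidin-2-one to give the acceptor 2-(trimethylsilyl)ethyl (E)-4-oxo-4-[(R)-2-oxo-4-phenyloxazolidin-3-yl]but-2-enoate F1.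
 - The arylcopper from 8 and CuBr·SMe2 (THF/Me2S, −20 °C) should add beta to the imide of the magnesium-chelated s-cis enoyl imide, on the face away from the phenyl group, setting C3 in 2-(trimethylsilyl)ethyl (S)-2-[4-(tert-butyldimethylsilyloxy)phenyl]-4-oxo-4-[(R)-2-oxo-4-phenyloxazolidin-3-yl]butanoate F2.
 - A single auxiliary would deliver aryl and benzyl to the same face of the fumarate and lead to the unwanted diastereomer, so the auxiliary is exchanged. LiOH/H2O2 (THF/H2O, 0 °C, brief, so that the aryl silyl ether should survive) releases (S)-3-[4-(tert-butyldimethylsilyloxy)phenyl]-4-oxo-4-[2-(trimethylsilyl)ethoxy]butanoic acid F3.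
 - The pivaloyl mixed anhydride of F3 (PivCl, Et3N) acylates lithiated (S)-4-benzyloxazolidin-2-one to give 2-(trimethylsilyl)ethyl (S)-4-[(S)-4-benzyl-2-oxooxazolidin-3-yl]-2-[4-(tert-butyldimethylsilyloxy)phenyl]-4-oxobutanoate F4.
 - NaHMDS (THF, −78 °C) deprotonates the imide CH2 kinetically under chelation control, and 6 alkylates the chelated Z-enolate anti to the auxiliary benzyl group. This should give 2-(trimethylsilyl)ethyl (2S,3S)-3-[(S)-4-benzyl-2-oxooxazolidine-3-carbonyl]-2-[4-(tert-butyldimethylsilyloxy)phenyl]-4-[3-(tert-butyldimethylsilyloxy)-4-(3-methylbut-2-en-1-yl)phenyl]butanoate F5.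
 - TBAF (THF, 0 °C to rt) removes the silylethyl ester and both aryl silyl ethers to give (2S,3S)-3-[(S)-4-benzyl-2-oxooxazolidine-3-carbonyl]-2-(4-hydroxyphenyl)-4-[3-hydroxy-4-(3-methylbut-2-en-1-yl)phenyl]butanoic acid F6.
 - MeOMgBr in MeOH/CH2Cl2 (0 °C) exchanges the auxiliary for the methyl ester while the C4 carboxylate stays inert, giving 15.

2. Step 6. What may go wrong: benzylation of the alkenylcopper may be slower than its equilibration through the copper allenolate, so that Z geometry is lost, or the copper species may simply be protonated on work-up. The fallback sets out from 8, 9 and 6 and returns at 12.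
 - The carbocupration is run as before through 10 and 11, and the alkenylcopper is quenched at −78 °C with iodine, a trap fast enough to outrun isomerisation. This gives dimethyl (E)-2-[4-(tert-butyldimethylsilyloxy)phenyl]-3-iodobut-2-enedioate (esters cis) F7.
 - Separately, 6 is converted with zinc dust and LiCl in THF into [3-(tert-butyldimethylsilyloxy)-4-(3-methylbut-2-en-1-yl)benzyl]zinc bromide F8.
 - Negishi coupling of F7 with F8 (Pd(OAc)2, SPhos, THF, rt) proceeds with retention at the alkenyl iodide and gives 12.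

3. Step 7. What may go wrong: loss of site selectivity between the two esters, or over-hydrolysis followed by ring closure to the anhydride during work-up. The fallback sets out from 12 and returns at 14.
 - Both esters and both silyl ethers are cleaved on purpose (LiOH in excess, THF/MeOH/H2O, 50 °C), and brief acidification to pH 3 with cold citric acid lets the diacid close to 3-(4-hydroxyphenyl)-4-[3-hydroxy-4-(3-methylbut-2-en-1-yl)benzyl]furan-2,5-dione F9.
 - Allyl alcohol with Et3N and catalytic DMAP should open the ring at the C4 carbonyl, the one not in conjugation with the 4-hydroxyphenyl ring. This gives (Z)-4-(allyloxy)-3-(4-hydroxyphenyl)-2-[3-hydroxy-4-(3-methylbut-2-en-1-yl)benzyl]-4-oxobut-2-enoic acid F10, kept as its triethylammonium salt.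
 - MeI with KHCO3 in DMF methylates the C1 carboxylate to give 1-allyl 4-methyl (Z)-2-(4-hydroxyphenyl)-3-[3-hydroxy-4-(3-methylbut-2-en-1-yl)benzyl]but-2-enedioate F11. This neutral diester can be separated by chromatography from any regioisomer, which is recycled through F9.
 - Pd(PPh3)4 with morpholine (THF, rt) removes the allyl group and gives 14.

Further compounds
F1 | step 8 | 2-(trimethylsilyl)ethyl (E)-4-oxo-4-[(R)-2-oxo-4-phenyloxazolidin-3-yl]but-2-enoate | C[Si](C)(C)CCOC(=O)/C=C/C(=O)N1[C@H](c2ccccc2)COC1=O
F2 | step 8 | 2-(trimethylsilyl)ethyl (S)-2-[4-(tert-butyldimethylsilyloxy)phenyl]-4-oxo-4-[(R)-2-oxo-4-phenyloxazolidin-3-yl]butanoate | C[Si](C)(C)CCOC(=O)[C@H](c1ccc(O[Si](C)(C)C(C)(C)C)cc1)CC(=O)N1[C@H](c2ccccc2)COC1=O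
F3 | step 8 | (S)-3-[4-(tert-butyldimethylsilyloxy)phenyl]-4-oxo-4-[2-(trimethylsilyl)ethoxy]butanoic acid | C[Si](C)(C)CCOC(=O)[C@H](c1ccc(O[Si](C)(C)C(C)(C)C)cc1)CC(=O)O
F4 | step 8 | 2-(trimethylsilyl)ethyl (S)-4-[(S)-4-benzyl-2-oxooxazolidin-3-yl]-2-[4-(tert-butyldimethylsilyloxy)phenyl]-4-oxobutanoate | C[Si](C)(C)CCOC(=O)[C@H](c1ccc(O[Si](C)(C)C(C)(C)C)cc1)CC(=O)N1[C@@H](Cc2ccccc2)COC1=O
F5 | step 8 | 2-(trimethylsilyl)ethyl (2S,3S)-3-[(S)-4-benzyl-2-oxooxazolidine-3-carbonyl]-2-[4-(tert-butyldimethylsilyloxy)phenyl]-4-[3-(tert-butyldimethylsilyloxy)-4-(3-methylbut-2-en-1-yl)phenyl]butanoate | C[Si](C)(C)CCOC(=O)[C@H](c1ccc(O[Si](C)(C)C(C)(C)C)cc1)[C@H](Cc1ccc(CC=C(C)C)c(O[Si](C)(C)C(C)(C)C)c1)C(=O)N1[C@@H](Cc2ccccc2)COC1=O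
F6 | step 8 | (2S,3S)-3-[(S)-4-benzyl-2-oxooxazolidine-3-carbonyl]-2-(4-hydroxyphenyl)-4-[3-hydroxy-4-(3-methylbut-2-en-1-yl)phenyl]butanoic acid | OC(=O)[C@H](c1ccc(O)cc1)[C@H](Cc1ccc(CC=C(C)C)c(O)c1)C(=O)N1[C@@H](Cc2ccccc2)COC1=O
F7 | step 6 | dimethyl (E)-2-[4-(tert-butyldimethylsilyloxy)phenyl]-3-iodobut-2-enedioate | COC(=O)/C(I)=C(\C(=O)OC)c1ccc(O[Si](C)(C)C(C)(C)C)cc1
F8 | step 6 | [3-(tert-butyldimethylsilyloxy)-4-(3-methylbut-2-en-1-yl)benzyl]zinc bromide | Br[Zn]Cc1ccc(CC=C(C)C)c(O[Si](C)(C)C(C)(C)C)c1
F9 | step 7 | 3-(4-hydroxyphenyl)-4-[3-hydroxy-4-(3-methylbut-2-en-1-yl)benzyl]furan-2,5-dione | O=C1OC(=O)C(c2ccc(O)cc2)=C1Cc1ccc(CC=C(C)C)c(O)c1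
F10 | step 7 | (Z)-4-(allyloxy)-3-(4-hydroxyphenyl)-2-[3-hydroxy-4-(3-methylbut-2-en-1-yl)benzyl]-4-oxobut-2-enoic acid | OC(=O)/C(Cc1ccc(CC=C(C)C)c(O)c1)=C(\C(=O)OCC=C)c1ccc(O)cc1
F11 | step 7 | 1-allyl 4-methyl (Z)-2-(4-hydroxyphenyl)-3-[3-hydroxy-4-(3-methylbut-2-en-1-yl)benzyl]but-2-enedioate | COC(=O)/C(Cc1ccc(CC=C(C)C)c(O)c1)=C(\C(=O)OCC=C)c1ccc(O)cc1
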